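The readings are simulated for an exercise, and the scatter is random.

Start from amounts: in percent of the substrate charged, the coupling partner of the north-west flask stands at 60.0 %, so it is the limiting reagent.

in all of them: substrate 0.10 M
- north-west: coupling partner 0.060 M; capture agent 2 mM; free catalyst 4.3 mM; the very flask that is asked about, followed so far
- north-east: coupling partner 0.060 M; capture agent 2 mM; free catalyst 2.1 mM; run made earlier
- flask: coupling partner 0.0600 M; capture agent 2.00 mM; free catalyst 4.3 mM; time 10 min

| run | time / min | target / % | substrate / % |
|---|---|---|---|
| north-west | 0.667 | 16 | 81 |
| north-west | 2.00 | 31 | 63 |
| north-west | 4.00 | 47 | 42 |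
| north-west | 6.00 | 48 | 39 |
| north-west | 8.00 | 48 | 33 |
| north-east | 0.833 | 12 | 91 |
| north-east | 2.50 | 19 | 69 |
| north-east | 5.00 | 34 | 55 |
| north-east | 8.00 | 41 | 39 |
| north-east | 10.0 | 43 | 40 |

(scatter of a reading: 2 percentage points)

- grey: at 10 min add coupling partner, 50.0 % of the amount charged, then wait 3.0 min
- teal: change nothing and wait 3.0 min more
- blue: at 10 min add free catalyst, 100 % of the amount charged, then wait 3.0 min
- violet: at 10 min add substrate, 50.0 % of the amount charged, then wait 3.0 min

- what is added takes up no volume worth counting
- a reading or a percentage of target counts all its forms, free or not

1. target, in percent of the substrate first charged, at 10 min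
2. which option adds most target ("none" when 2 percentage points or less is all one gets) (grey / teal / blue / violet / none)
3. target present, in percent of the substrate first charged, after teal
4. target present, in percent of the substrate first charged, after violet

Add target and substrate in the north-west run: the sum falls from 97.0 % to 81.0 %. Assume a side route that takes one substrate and one target each time. The partner left is then the ceiling, less target, less the missing sum divided by two: 26.0 % at 2.00 min, 7.50 % at 4.00 min, and 2.50 % at 8.00 min, which is of a size with the scatter. The fast rung is this partner of the north-west run: the fraction left between the first two of these values gives a half-life, as a reading, of 1.12 min.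

The slow rung is the leak. Take the fall of the sum per minute in the north-west run, divide it by two, and divide again by the product of target and substrate at 4.00 min. This gives 0.0553 min⁻¹, the leak constant: the share of target lost per minute for each whole charge of substrate standing in the flask. With the substrate of the last reading, target has a half-life of 38.0 min, far slower than the partner. So the north-west flask climbs, then looks flat while it slowly loses target. With the partner down near the scatter, the substrate taken as steady over the wait and no new target counted, the fraction of target left after a wait is exp(−leak constant × substrate × wait).

My reckoning from the last reading gives 46.3 % now, 43.8 % after teal and 40.3 % after violet. I choose grey, as the partner's half-life is shorter than the wait.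

The forecast says 48 % now, grey as the best option, 48 % after teal and 52 % after violet; of adding substrate it says that this “gives about +5 at most, and nothing if partner is truly spent”. Its change from now to violet differs from mine in sign.

The flask gives 46.2 %, and grey adds most, 13 percentage points; teal ends at 43.9 % and violet at 39.7 %.

    free catalyst + target ⇌ idle complex (K = 9.30 M⁻¹, k = 0.165 M⁻¹ s⁻¹)
    capture agent + catalyst intermediate C → trapped intermediate (k = 1.66 M⁻¹ s⁻¹)
    catalyst intermediate C ⇌ free catalyst + target (K = 0.190 M, k = 0.346 s⁻¹)
    substrate + catalyst intermediate A ⇌ catalyst intermediate B (K = 15.0 M⁻¹, k = 5.01 M⁻¹ s⁻¹)
    coupling partner + free catalyst → catalyst intermediate A (k = 4.06 M⁻¹ s⁻¹)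
    substrate + target → side product (k = 0.0120 M⁻¹ s⁻¹)
    catalyst intermediate B → catalyst intermediate C (k = 23.3 s⁻¹)

At 10.0 min the flask holds 28.7 % substrate and 0.785 % of its partner charge, with side product at 23.6 %. Violet adds substrate, 50.0 % of the charge, and the leak constant then reckons target at 40.6 %. Left until 40 min, the same flask has 12.8 % substrate; the mean of its substrate at the two times reckons target at 32.8 %, and that flask stands at 30.9 %.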